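## The problem

Compound 28 is a cyclohexane in which five of the seven carbons carry oxygen. C1 is quaternary and bears a tertiary hydroxyl and the benzoyloxymethyl carbon C7. C2 and C6 are secondary carbinols on either side of it, C5 carries the second benzoate, and C3–C4 is an unoxygenated CH2–CH2 pair. The four stereocentres C1, C2, C5 and C6 are contiguous: the C1 hydroxyl is trans to the hydroxyls at C2 and C6 (so C7 is cis to both), and the C5 benzoate is trans to the C6 hydroxyl. C5 and C6 form a trans-diol unit of the kind a hexose supplies. C1 and C2 have to be made, and a stereocentre next to C5 can relay its chirality to them if it is consumed in a stereospecific step. Two of five oxygens are acylated, so O5 and O7 must be told apart from O1, O2 and O6 before the esters go on. Once present, the benzoates exclude hydride, alkoxide and strong base, which would cleave them or move the O5 ester to O6. The enabling feature is that C1 carries an oxygen and a one-carbon branch at C7, and is bonded to the carbinol C2 whose neighbour C3 begins the unoxygenated pair. With C7 read as an ester carbonyl, C1 as its α-carbon and C3=C4 as an alkene, C1–C2 is the bond made in an ester-enolate [3,3] shift in which the ester oxygen leaves C4. The shift converts a six-membered lactone into a six-membered carbocycle: the ring oxygen and C7 leave the ring, C2 and C3 enter it.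

## Retrosynthesis

Target numbering (C1–C7) is used for the carbocycles. In the lactones, C1–C7 of the heptenonolactone correspond to target C7, C1, C6, C5, C4, C3 and C2.

**28 from 26.** The last cut removes the benzyl ether at O2 and the benzyloxymethyl ether at O6 and adds hydrogen to C3=C4, all in one reductive operation on dibenzoate 26. Keeping the alkene and the two ethers to the end means no free secondary hydroxyl competes during benzoylation. The forward step must saturate the alkene without cleaving the allylic C–O bonds.

**26 from 22.** The two ester C–O bonds are cut in turn: 26 comes from diol 25, 25 from the primary benzoate 24, and 24 from alcohol 22 with benzoyl chloride 23. Between the two acylations the 2-naphthylmethyl ethers at O1 and O5 are cleaved oxidatively. The primary hydroxyl is acylated first because a free hydroxyl next to the tertiary naphthylmethyl ether could trap the oxidised ether as a cyclic acetal. The tertiary C1 hydroxyl freed with O5 needs no protection, since it does not acylate under the conditions that esterify O5.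

**22 from 21.** C7 is taken back to the carboxyl level, giving acid 21. This is a single hydride reduction with no stereochemical demand.

**21 from 18 (key disconnection).** The C1–C2 bond is cut and the O–C4 bond re-formed, turning cyclohexenecarboxylic acid 21 into δ-lactone 18, which carries an (E)-2-benzyloxyvinyl group on its carbinol carbon. Against cuts that build C1 by addition to a ring ketone, this one forms the quaternary centre, its oxygen and its carbon branch in the C–C bond-forming step, with both new stereocentres fixed by a concerted transition state. The precursor has three stereocentres that matter (lactone C3, C4, C5) and all lie on a sugar chain. The configuration at lactone C2 is erased in the ketene acetal, so it can be whatever the cheapest sugar provides. The forward reaction needs O-silylation faster than β-elimination, and an (E)-enol ether of high isomeric purity.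

**18 from 13.** The benzyloxymethyl group at lactone O3 is removed to give hydroxy lactone 16 (reagent: benzyl chloromethyl ether 17). The acyl C–O bond and the C1 oxidation level are then taken back to triol 13. Oxidative lactonisation of a 1,5-diol makes the lactone directly from a primary alcohol and needs no acid, which the γ-oxygenated enol ether would not survive. Only the allylic hydroxyl can close a six-membered ring, so the third hydroxyl of 13 needs no protection until the lactone exists.

**13 from 9.** The enol ether C–O bond is cut to the (E)-alkenylboronate 11 and benzyl alcohol 12. The boronate is cut at its C=C bond to the terminal alkene 9 and vinylboronic acid pinacol ester 10. An alkoxymethylene Wittig reaction would make the same bond in one step but without control of geometry. The two-step route fixes the (E) geometry in the metathesis and transfers it with retention.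

**9 from 7.** The terminal C=C bond is cut to lactol 7 and the methylene unit of phosphonium salt 8. Read from this end, the D-gluco chain already has the required configuration: the carbons that become target C4, C5 and C6 are glucose C2, C3 and C4, glucose C5 becomes the α-carbon whose configuration is lost, and glucose C6 becomes C7. No inversion is needed.

**7 from 1.** The protecting groups are taken off in reverse order: lactol 7 comes from acetonide 5, 5 from trityl ether 3 and 2-(bromomethyl)naphthalene 4, and 3 from commercial acetonide 1 and trityl chloride 2. The 2-naphthylmethyl group is chosen over 4-methoxybenzyl because it survives the acid that opens the acetonide.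

## Roads not taken

Alternative 1: The cut is at the C1–O and C2–O bonds of a ring that is already in place. In the forward direction, cyclohexa-1,5-dien-1-ylmethanol A1 would be epoxidised at its allylic alkene under Sharpless titanium–tartrate control to give epoxy alcohol A2. Invertive opening at C2 would then give the trans C1/C2 diol. Its merits are real: an achiral precursor, absolute configuration from a catalyst, C3–C4 saturated from the start, almost no protecting groups, and probably half the step count of the chosen plan. Its weak points are structural. The alkene to be epoxidised is one half of a conjugated diene, so A2 is a vinyl epoxide that opens by conjugate as well as direct attack. The remaining C5=C6 alkene must then be converted into a trans C5-benzoate/C6-hydroxyl pair with C6–O cis to C7, and the only guide for regio- and facial selectivity is the substrate. O5 must also be esterified in the presence of O6 and O2. The chosen plan is longer, but takes C5 and C6 from a sugar and sets C1 and C2 in one stereospecific step, so no centre depends on a late substrate-controlled oxidation.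

Alternative 2: The cut is at C2–C3 and C5–C6, a [3+3] annulation. A chiral secondary amine would convert 2,2-dimethyl-1,3-dioxan-5-one A3 into an enamine that adds to acrolein A4 and then closes by aldol reaction to the bridged hydroxy ketone A5. This would form the ring and the oxygenated centres C2, C5 and C6 in one operation from two achiral compounds, with the cis C2/C6 oxygens already tied in one acetal and a C1 ketone ready to receive C7. In step count it would be far better than the chosen plan. The weak points lie in the key step. Acrolein must react as a Michael acceptor with an enamine that is also a good aldol donor. A second enolisation at the other α-carbon must then close a bicyclo[3.3.1] ring with the C5 hydroxyl trans to the C6 oxygen. The enantioselectivity depends only on which α-carbon ends up next to the carbinol. C7 and the C1 oxygen must afterwards be added to the bridging carbonyl with the oxygen on the face away from the acetal oxygens, most plausibly by methylenation and dihydroxylation from the carbocycle side. The chosen plan gives up this brevity for known absolute configuration and a key step whose stereochemistry follows from its geometry.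

Alternative 3: The cut is at C1–C6. A nucleophilic trialkylphosphine would add to the vinyl ketone of keto aldehyde A7, made from glutamic acid A6, and the resulting enolate carbon would attack the aldehyde to give the 2-methylene-3-hydroxycyclohexanone A8. The attractions are a short sequence, C5 from the chiral pool with its benzoate in place from the start, C3–C4 saturated throughout, and an exocyclic alkene whose dihydroxylation anti to the two allylic oxygens would give the C1 hydroxyl trans to both neighbours, as the target requires. In protecting-group economy it is better than the chosen plan. Against it: the required (R) configuration corresponds to the unnatural D-acid A6 unless an inversion is added, and the α-benzoyloxy aldehyde in A7 can epimerise or lose benzoate under the nucleophilic catalyst. The C6 carbinol must form trans to the C5 benzoate under 1,2-induction only, and the new alkoxide sits next to the ester and can take it over. The C2 ketone must then be reduced to give the C2 hydroxyl cis to the C6 hydroxyl. That makes three separate substrate-controlled events, where the chosen plan has one concerted step with two inherited centres.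

Key step: step 9

Assumption: compounds 1, 2, 4, 8, 10, 12, 17 and 23 are taken as commercial. Lactol 7 is used as its anomeric mixture. The configuration at the α-carbon of lactone 18 is of no consequence because it becomes trigonal in the ketene acetal.

Step 1
Reactants: 1 1,2-O-isopropylidene-α-D-glucofuranose; 2 trityl chloride
Product: 3 1,2-O-isopropylidene-6-O-trityl-α-D-glucofuranose
Conditions: TrCl (1.1 equiv), pyridine, DMAP (cat.), 23 °C
Reagents that add atoms: trityl chloride (2), ClC(c1ccccc1)(c1ccccc1)c1ccccc1
Why: Tritylation is selective for the only primary hydroxyl because of the bulk of the trityl group; the 3- and 5-hydroxyls stay free for the next step.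

Step 2
Reactants: 3 1,2-O-isopropylidene-6-O-trityl-α-D-glucofuranose; 4 2-(bromomethyl)naphthalene
Product: 5 1,2-O-isopropylidene-3,5-di-O-(2-naphthylmethyl)-6-O-trityl-α-D-glucofuranose
Conditions: NaH (2.6 equiv), 4 (2.4 equiv), Bu4NI (cat.), DMF, 0 → 23 °C
Reagents that add atoms: 2-(bromomethyl)naphthalene (4), BrCc1ccc2ccccc2c1
Why: Williamson etherification of both secondary alkoxides; the 2-naphthylmethyl ether survives the aqueous acid of step 3, where a 4-methoxybenzyl ether would not, and is still removable by oxidation later.

Step 3
Reactants: 5 1,2-O-isopropylidene-3,5-di-O-(2-naphthylmethyl)-6-O-trityl-α-D-glucofuranose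
Product: 7 3,5-di-O-(2-naphthylmethyl)-D-glucofuranose (anomeric mixture), via detritylated acetonide 6 (not isolated)
Conditions: 1 M aq. H2SO4–1,4-dioxane (1:3), 80 °C
Reagents that add atoms: none
Why: Acid hydrolysis first ionises the trityl ether and then opens the 1,2-O-isopropylidene acetal to the hemiacetal; arylmethyl ethers are stable to hot dilute acid and no stereocentre is touched.

Step 4
Reactants: 7 3,5-di-O-(2-naphthylmethyl)-D-glucofuranose; 8 methyltriphenylphosphonium bromide
Product: 9 1,2-dideoxy-4,6-di-O-(2-naphthylmethyl)-D-gluco-hept-1-enitol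
Conditions: Ph3PCH3Br (5 equiv), KOtBu (5 equiv), THF, 0 → 45 °C
Reagents that add atoms: methyltriphenylphosphonium bromide (8), C[P+](c1ccccc1)(c1ccccc1)c1ccccc1.[Br-]
Why: Wittig methylenation of the hydroxy aldehyde in equilibrium with the lactol, a reaction established for aldoses that keep a free 2-hydroxyl; the 2-alkoxide disfavours enolisation, so the configuration at glucose C2 (the future chirality-transferring carbinol) should be kept.

Step 5
Reactants: 9 1,2-dideoxy-4,6-di-O-(2-naphthylmethyl)-D-gluco-hept-1-enitol; 10 vinylboronic acid pinacol ester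
Product: 11 (E)-1,2-dideoxy-4,6-di-O-(2-naphthylmethyl)-1-(4,4,5,5-tetramethyl-1,3,2-dioxaborolan-2-yl)-D-gluco-hept-1-enitol
Conditions: 10 (4 equiv), second-generation Grubbs catalyst (5 mol %), 1,4-benzoquinone (10 mol %), CH2Cl2, 40 °C
Reagents that add atoms: vinylboronic acid pinacol ester (10), C=CB1OC(C)(C)C(C)(C)O1
Why: Olefin cross-metathesis of a terminal alkene with a vinylboronate; the bulky boronate and the branched allylic carbon should give the (E)-alkenylboronate, free hydroxyls are tolerated, and benzoquinone suppresses alkene migration.

Step 6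
Reactants: 11 (E)-alkenylboronate; 12 benzyl alcohol
Product: 13 (E)-1-benzyloxy-1,2-dideoxy-4,6-di-O-(2-naphthylmethyl)-D-gluco-hept-1-enitol
Conditions: Cu(OAc)2 (2 equiv), Et3N (4 equiv), BnOH as solvent, air, 23 °C; chromatography on Et3N-deactivated silica
Reagents that add atoms: benzyl alcohol (12), OCc1ccccc1
Why: Chan–Lam-type copper-promoted C–O coupling of an alkenylboronate with an alcohol, which transfers the alkenyl group with retention of the (E) geometry; benzyl alcohol as solvent outcompetes the hydroxyls of the substrate.

Step 7
Reactants: 13 (E)-1-benzyloxy-1,2-dideoxy-4,6-di-O-(2-naphthylmethyl)-D-gluco-hept-1-enitol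
Product: 16 (E)-7-benzyloxy-6,7-dideoxy-2,4-di-O-(2-naphthylmethyl)-L-gulo-hept-6-enono-1,5-lactone, via hydroxy aldehyde 14 (not isolated), via six-membered lactol 15 (not isolated)
Conditions: [Cu(MeCN)4]OTf (10 mol %), 2,2′-bipyridine (10 mol %), TEMPO (10 mol %), N-methylimidazole (20 mol %), MeCN, air, 23 °C
Reagents that add atoms: none
Why: Copper/nitroxyl aerobic oxidation is selective for the primary hydroxyl; aldehyde 14 is captured by the allylic C3 hydroxyl of 13 as lactol 15, which is oxidised on to the δ-lactone (oxidative lactonisation of a 1,5-diol). The other secondary hydroxyl could only close a four-membered ring and stays free, and the medium is neutral to basic as the acid-labile enol ether requires.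

Step 8
Reactants: 16 (E)-7-benzyloxy-6,7-dideoxy-2,4-di-O-(2-naphthylmethyl)-L-gulo-hept-6-enono-1,5-lactone; 17 benzyl chloromethyl ether
Product: 18 (E)-7-benzyloxy-3-O-(benzyloxymethyl)-6,7-dideoxy-2,4-di-O-(2-naphthylmethyl)-L-gulo-hept-6-enono-1,5-lactone
Conditions: BnOCH2Cl (3 equiv), iPr2NEt (6 equiv), Bu4NI (cat.), CH2Cl2, 0 → 35 °C
Reagents that add atoms: benzyl chloromethyl ether (17), ClCOCc1ccccc1
Why: Alkylation of the remaining hydroxyl with an α-chloro ether and a hindered amine is mild enough for the lactone and the enol ether; the benzyloxymethyl ether withstands amide base, hydride and DDQ and is removed in the final hydrogenolysis.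

Step 9
Reactants: 18 (E)-7-benzyloxy-3-O-(benzyloxymethyl)-6,7-dideoxy-2,4-di-O-(2-naphthylmethyl)-L-gulo-hept-6-enono-1,5-lactone
Product: 21 (1S,2R,5R,6S)-2-(benzyloxy)-6-[(benzyloxy)methoxy]-1,5-bis(naphthalen-2-ylmethoxy)cyclohex-3-ene-1-carboxylic acid, via silyl ketene acetal 19 (not isolated), via trimethylsilyl ester 20 (not isolated)
Conditions: Me3SiCl (4 equiv), Et3N (4 equiv), THF, −78 °C; KN(SiMe3)2 (1.3 equiv, toluene), −78 °C; then −78 → 23 °C, then 60 °C; 1 M HCl work-up
Reagents that add atoms: none
Why: KN(SiMe3)2 removes the α-proton of 18 with Me3SiCl already present, so the enolate is O-silylated as it forms to the cyclic ketene acetal 19, a 3-oxa-1,5-diene whose termini are the ketene acetal carbon (target C1) and the enol ether carbon (target C2). On warming, 19 undergoes a concerted suprafacial [3,3] sigmatropic shift (Ireland–Claisen rearrangement): C1–C2 forms, the ring O–C4 bond breaks, C3=C4 appears, and the former carbonyl carbon becomes silyl carboxylate 20, hydrolysed on work-up to 21. The closest known reaction type is the Ireland–Claisen rearrangement of six-membered lactones with an alkenyl group on the carbinol carbon, which gives cyclohexenecarboxylic acids. The cyclohexene closes by bond formation between the two termini held on one face of the lactone by the two-carbon tether C5–C6, which allows only a boat, bicyclo[2.2.2]octane-like transition state. C1 is controlled by the carbinol carbon C4, itself destroyed in the step: the vinyl group is trans to the C6 oxygen, so the new bond forms on that face and the carboxyl ends cis to the C6 oxygen and trans to the C5 oxygen. C2 is controlled by the (E) geometry of the enol ether, which in the boat places the benzyloxy group cis to the carboxyl. The step needs O-silylation to outrun β-elimination of the C6 alkoxy group, and concerted rather than ionic cleavage of the allylic C4–O bond; trapping at −78 °C by the silyl chloride already present and the basic medium free of Lewis acid should secure both. The α-configuration of 18 is lost in 19 and has no influence.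

Step 10
Reactants: 21 (1S,2R,5R,6S)-2-(benzyloxy)-6-[(benzyloxy)methoxy]-1,5-bis(naphthalen-2-ylmethoxy)cyclohex-3-ene-1-carboxylic acid
Product: 22 [(1S,2R,5R,6S)-2-(benzyloxy)-6-[(benzyloxy)methoxy]-1,5-bis(naphthalen-2-ylmethoxy)cyclohex-3-en-1-yl]methanol
Conditions: LiAlH4 (4 equiv), THF, 0 → 40 °C; H2O, 15% aq. NaOH work-up
Reagents that add atoms: none
Why: LiAlH4 reduces the hindered α-alkoxy carboxylic acid through its aluminium carboxylate to the primary alcohol; the ethers and the isolated alkene are inert and no stereocentre is involved.

Step 11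
Reactants: 22 primary alcohol; 23 benzoyl chloride
Product: 24 [(1S,2R,5R,6S)-2-(benzyloxy)-6-[(benzyloxy)methoxy]-1,5-bis(naphthalen-2-ylmethoxy)cyclohex-3-en-1-yl]methyl benzoate
Conditions: BzCl (1.2 equiv), pyridine, CH2Cl2, 0 °C
Reagents that add atoms: benzoyl chloride (23), O=C(Cl)c1ccccc1
Why: Acylation of the only free hydroxyl; doing it before the oxidative ether cleavage leaves no free hydroxyl next to the tertiary naphthylmethyl ether that could trap the oxidised ether as a cyclic acetal.

Step 12
Reactants: 24 primary benzoate
Product: 25 [(1S,2R,5R,6S)-2-(benzyloxy)-6-[(benzyloxy)methoxy]-1,5-dihydroxycyclohex-3-en-1-yl]methyl benzoate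
Conditions: DDQ (3 equiv), CH2Cl2–pH 7 phosphate buffer (10:1), 0 → 23 °C
Reagents that add atoms: none
Why: DDQ oxidises the electron-rich 2-naphthylmethyl ethers by hydride abstraction to oxocarbenium ions that water hydrolyses; benzyl and benzyloxymethyl ethers and the benzoate react much more slowly.

Step 13
Reactants: 25 diol; 23 benzoyl chloride
Product: 26 [(1S,2R,5R,6S)-5-(benzoyloxy)-2-(benzyloxy)-6-[(benzyloxy)methoxy]-1-hydroxycyclohex-3-en-1-yl]methyl benzoate
Conditions: BzCl (1.5 equiv), pyridine, DMAP (cat.), CH2Cl2, 0 → 23 °C
Reagents that add atoms: benzoyl chloride (23), O=C(Cl)c1ccccc1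
Why: Benzoylation under nucleophilic catalysis acylates the secondary allylic hydroxyl at C5; the tertiary C1 hydroxyl, flanked by three substituted carbons, should not react under these conditions.

Step 14
Reactants: 26 dibenzoate
Product: 28 [(1S,2R,5R,6S)-5-(benzoyloxy)-1,2,6-trihydroxycyclohexyl]methyl benzoate (target numbering), via saturated ether 27 (not isolated)
Conditions: H2 (1 atm), 10% Pd/C, EtOAc, 23 °C; then MeOH, Pd(OH)2/C, H2 (1 atm), 23 °C
Reagents that add atoms: none
Why: Heterogeneous hydrogenation saturates the cis-disubstituted alkene in the aprotic solvent (27), and hydrogenolysis in the second stage cleaves the benzyl and benzyloxymethyl ethers. Benzoates are inert, the neutral medium avoids acyl migration, and no stereocentre is formed.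

Compound list

1 | 1,2-O-isopropylidene-α-D-glucofuranose | CC1(C)O[C@H]2O[C@H]([C@H](O)CO)[C@H](O)[C@H]2O1 | starting material
2 | trityl chloride | ClC(c1ccccc1)(c1ccccc1)c1ccccc1 | starting material
3 | 1,2-O-isopropylidene-6-O-trityl-α-D-glucofuranose | CC1(C)O[C@H]2O[C@H]([C@H](O)COC(c3ccccc3)(c3ccccc3)c3ccccc3)[C@H](O)[C@H]2O1 | intermediate
4 | 2-(bromomethyl)naphthalene | BrCc1ccc2ccccc2c1 | starting material
5 | 1,2-O-isopropylidene-3,5-di-O-(2-naphthylmethyl)-6-O-trityl-α-D-glucofuranose | CC1(C)O[C@H]2O[C@H]([C@H](OCc3ccc4ccccc4c3)COC(c3ccccc3)(c3ccccc3)c3ccccc3)[C@H](OCc3ccc4ccccc4c3)[C@H]2O1 | intermediate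
6 | 1,2-O-isopropylidene-3,5-di-O-(2-naphthylmethyl)-α-D-glucofuranose (detritylated acetonide) | CC1(C)O[C@H]2O[C@H]([C@H](OCc3ccc4ccccc4c3)CO)[C@H](OCc3ccc4ccccc4c3)[C@H]2O1 | intermediate
7 | 3,5-di-O-(2-naphthylmethyl)-D-glucofuranose (anomeric mixture) | OC1O[C@H]([C@H](OCc2ccc3ccccc3c2)CO)[C@H](OCc2ccc3ccccc3c2)[C@H]1O | intermediate
8 | methyltriphenylphosphonium bromide | C[P+](c1ccccc1)(c1ccccc1)c1ccccc1.[Br-] | starting material
9 | 1,2-dideoxy-4,6-di-O-(2-naphthylmethyl)-D-gluco-hept-1-enitol | C=C[C@H](O)[C@@H](OCc1ccc2ccccc2c1)[C@H](O)[C@H](OCc1ccc2ccccc2c1)CO | intermediate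
10 | vinylboronic acid pinacol ester | C=CB1OC(C)(C)C(C)(C)O1 | starting material
11 | (E)-1,2-dideoxy-4,6-di-O-(2-naphthylmethyl)-1-(4,4,5,5-tetramethyl-1,3,2-dioxaborolan-2-yl)-D-gluco-hept-1-enitol | CC1(C)OB(/C=C/[C@H](O)[C@@H](OCc2ccc3ccccc3c2)[C@H](O)[C@H](OCc2ccc3ccccc3c2)CO)OC1(C)C | intermediate
12 | benzyl alcohol | OCc1ccccc1 | starting material
13 | (E)-1-benzyloxy-1,2-dideoxy-4,6-di-O-(2-naphthylmethyl)-D-gluco-hept-1-enitol | c1ccccc1CO/C=C/[C@H](O)[C@@H](OCc1ccc2ccccc2c1)[C@H](O)[C@H](OCc1ccc2ccccc2c1)CO | intermediate
14 | (E)-7-benzyloxy-6,7-dideoxy-2,4-di-O-(2-naphthylmethyl)-aldehydo-L-gulo-hept-6-enose (hydroxy aldehyde) | O=C[C@@H](OCc1ccc2ccccc2c1)[C@@H](O)[C@H](OCc1ccc2ccccc2c1)[C@@H](O)/C=C/OCc1ccccc1 | intermediate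
15 | (E)-7-benzyloxy-6,7-dideoxy-2,4-di-O-(2-naphthylmethyl)-L-gulo-hept-6-enopyranose (six-membered lactol) | OC1[C@@H](OCc2ccc3ccccc3c2)[C@@H](O)[C@H](OCc2ccc3ccccc3c2)[C@H](/C=C/OCc2ccccc2)O1 | intermediate
16 | (E)-7-benzyloxy-6,7-dideoxy-2,4-di-O-(2-naphthylmethyl)-L-gulo-hept-6-enono-1,5-lactone | O=C1[C@@H](OCc2ccc3ccccc3c2)[C@@H](O)[C@H](OCc2ccc3ccccc3c2)[C@H](/C=C/OCc2ccccc2)O1 | intermediate
17 | benzyl chloromethyl ether | ClCOCc1ccccc1 | starting material
18 | (E)-7-benzyloxy-3-O-(benzyloxymethyl)-6,7-dideoxy-2,4-di-O-(2-naphthylmethyl)-L-gulo-hept-6-enono-1,5-lactone | O=C1[C@@H](OCc2ccc3ccccc3c2)[C@@H](OCOCc2ccccc2)[C@H](OCc2ccc3ccccc3c2)[C@H](/C=C/OCc2ccccc2)O1 | intermediate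
19 | trimethylsilyl ketene acetal of 18 (silyl ketene acetal; ring stereocentres as in 18) | C[Si](C)(C)OC1=C(OCc2ccc3ccccc3c2)[C@@H](OCOCc2ccccc2)[C@H](OCc2ccc3ccccc3c2)[C@H](/C=C/OCc2ccccc2)O1 | intermediate
20 | trimethylsilyl ester of acid 21 | C[Si](C)(C)OC(=O)[C@]1(OCc2ccc3ccccc3c2)[C@H](OCc2ccccc2)C=C[C@@H](OCc2ccc3ccccc3c2)[C@@H]1OCOCc1ccccc1 | intermediate
21 | (1S,2R,5R,6S)-2-(benzyloxy)-6-[(benzyloxy)methoxy]-1,5-bis(naphthalen-2-ylmethoxy)cyclohex-3-ene-1-carboxylic acid | OC(=O)[C@]1(OCc2ccc3ccccc3c2)[C@H](OCc2ccccc2)C=C[C@@H](OCc2ccc3ccccc3c2)[C@@H]1OCOCc1ccccc1 | intermediate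
22 | [(1S,2R,5R,6S)-2-(benzyloxy)-6-[(benzyloxy)methoxy]-1,5-bis(naphthalen-2-ylmethoxy)cyclohex-3-en-1-yl]methanol | OC[C@]1(OCc2ccc3ccccc3c2)[C@H](OCc2ccccc2)C=C[C@@H](OCc2ccc3ccccc3c2)[C@@H]1OCOCc1ccccc1 | intermediate
23 | benzoyl chloride | O=C(Cl)c1ccccc1 | starting material
24 | [(1S,2R,5R,6S)-2-(benzyloxy)-6-[(benzyloxy)methoxy]-1,5-bis(naphthalen-2-ylmethoxy)cyclohex-3-en-1-yl]methyl benzoate | O=C(OC[C@]1(OCc2ccc3ccccc3c2)[C@H](OCc2ccccc2)C=C[C@@H](OCc2ccc3ccccc3c2)[C@@H]1OCOCc1ccccc1)c1ccccc1 | intermediate
25 | [(1S,2R,5R,6S)-2-(benzyloxy)-6-[(benzyloxy)methoxy]-1,5-dihydroxycyclohex-3-en-1-yl]methyl benzoate | O=C(OC[C@]1(O)[C@H](OCc2ccccc2)C=C[C@@H](O)[C@@H]1OCOCc1ccccc1)c1ccccc1 | intermediate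
26 | [(1S,2R,5R,6S)-5-(benzoyloxy)-2-(benzyloxy)-6-[(benzyloxy)methoxy]-1-hydroxycyclohex-3-en-1-yl]methyl benzoate | O=C(OC[C@]1(O)[C@H](OCc2ccccc2)C=C[C@@H](OC(=O)c2ccccc2)[C@@H]1OCOCc1ccccc1)c1ccccc1 | intermediate
27 | [(1S,2R,5R,6S)-5-(benzoyloxy)-2-(benzyloxy)-6-[(benzyloxy)methoxy]-1-hydroxycyclohexyl]methyl benzoate (saturated ether) | O=C(OC[C@]1(O)[C@H](OCc2ccccc2)CC[C@@H](OC(=O)c2ccccc2)[C@@H]1OCOCc1ccccc1)c1ccccc1 | intermediate
28 | [(1S,2R,5R,6S)-5-(benzoyloxy)-1,2,6-trihydroxycyclohexyl]methyl benzoate (target numbering; CNP0264996.1) | O=C(OC[C@]1(O)[C@H](O)CC[C@@H](OC(=O)c2ccccc2)[C@@H]1O)c1ccccc1 | target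

Total step count: 14. Longest linear sequence: 14 steps (from 1 to 28).

Least certain steps

Step 9 (key step). The most likely failure is β-elimination of the benzyloxymethoxy group from the lactone enolate before silicon traps it, giving an unsaturated lactone. A second possibility is ionisation of the allylic C–O bond next to the enol ether, which would scramble the chirality transfer. Fallback: set out from hydroxy lactone 16 and use its dianion. LiN(iPr)2 (2.2 equiv) at −78 °C gives the alkoxide enolate, in which the β-oxygen is an oxide and cannot leave. Me3SiCl and warming then bring about the same rearrangement, and hydrolysis should give the 6-hydroxy acid F1. BnOCH2Cl with iPr2NEt converts F1 into the benzyloxymethyl ether benzyloxymethyl ester F2, and LiAlH4 reduces the ester to alcohol 22, where the route is rejoined.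

Step 4. The lactol carries three acidic hydroxyls, so olefination of the polyalkoxide may be incomplete, and the strongly basic ylide may epimerise the carbon next to the aldehyde through an enediolate. Fallback: from 7, Seyferth–Gilbert homologation in the Ohira–Bestmann form (dimethyl (1-diazo-2-oxopropyl)phosphonate, K2CO3, MeOH) gives the terminal alkyne F3 under carbonate rather than ylide basicity. Copper-catalysed syn protoboration (CuCl, NaOtBu, Xantphos, B2pin2, MeOH) then gives the (E)-alkenylboronate 11 directly. This also bypasses the cross-metathesis of step 5.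

Step 6. Protodeboronation or oxidative homocoupling of the alkenylboronate may outrun C–O coupling, and the substrate's own hydroxyls may be etherified. Fallback: from 7, a Wittig reaction with the ylide from (benzyloxymethyl)triphenylphosphonium chloride and KOtBu gives the enol ether in one step as an E/Z mixture. Chromatography on deactivated silica separates 13 from its (Z) isomer F4. This is shorter, but it gives up control of geometry and loses material.

Step 7. The oxidation may stall at the lactol, or the γ-hydroxy enol ether may be lost through acid-promoted ionisation or attack of the oxidant on the electron-rich alkene. Fallback: change the order so that the oxidation precedes the enol ether. From boronate 11, TEMPO with PhI(OAc)2 in CH2Cl2 gives the boronate hydroxy lactone F5, and BnOCH2Cl with iPr2NEt gives F6. Copper-promoted coupling of F6 with benzyl alcohol 12 (5 equiv, Cu(OAc)2, Et3N, CH2Cl2) then gives 18, with the limited amount of alcohol keeping the lactone closed.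

Step 14. On palladium the allylic C–O bonds at C2 (benzyl ether) and C5 (benzoate) may undergo hydrogenolysis before the alkene is saturated, leading to deoxygenation. Fallback: from 26, reduce the alkene with diimide (2-nitrobenzenesulfonohydrazide, Et3N, CH2Cl2), which cannot cleave C–O bonds, and isolate 27. Then hydrogenolyse the two ethers over Pd(OH)2/C to reach 28.

Further compounds

F1 | step 9 | 2-(benzyloxy)-6-hydroxy-1,5-bis(naphthalen-2-ylmethoxy)cyclohex-3-ene-1-carboxylic acid, ring configuration as in 21 | OC(=O)[C@]1(OCc2ccc3ccccc3c2)[C@H](OCc2ccccc2)C=C[C@@H](OCc2ccc3ccccc3c2)[C@@H]1O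
F2 | step 9 | benzyloxymethyl 2-(benzyloxy)-6-[(benzyloxy)methoxy]-1,5-bis(naphthalen-2-ylmethoxy)cyclohex-3-ene-1-carboxylate, ring configuration as in 21 | O=C(OCOCc1ccccc1)[C@]1(OCc2ccc3ccccc3c2)[C@H](OCc2ccccc2)C=C[C@@H](OCc2ccc3ccccc3c2)[C@@H]1OCOCc1ccccc1
F3 | step 4 | 1,2-dideoxy-4,6-di-O-(2-naphthylmethyl)-D-gluco-hept-1-ynitol | C#C[C@H](O)[C@@H](OCc1ccc2ccccc2c1)[C@H](O)[C@H](OCc1ccc2ccccc2c1)CO
F4 | step 6 | (Z)-1-benzyloxy-1,2-dideoxy-4,6-di-O-(2-naphthylmethyl)-D-gluco-hept-1-enitol | c1ccccc1CO/C=C\[C@H](O)[C@@H](OCc1ccc2ccccc2c1)[C@H](O)[C@H](OCc1ccc2ccccc2c1)CO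
F5 | step 7 | (E)-6,7-dideoxy-2,4-di-O-(2-naphthylmethyl)-7-(4,4,5,5-tetramethyl-1,3,2-dioxaborolan-2-yl)-L-gulo-hept-6-enono-1,5-lactone | O=C1[C@@H](OCc2ccc3ccccc3c2)[C@@H](O)[C@H](OCc2ccc3ccccc3c2)[C@H](/C=C/B2OC(C)(C)C(C)(C)O2)O1
F6 | step 7 | (E)-3-O-(benzyloxymethyl)-6,7-dideoxy-2,4-di-O-(2-naphthylmethyl)-7-(4,4,5,5-tetramethyl-1,3,2-dioxaborolan-2-yl)-L-gulo-hept-6-enono-1,5-lactone | O=C1[C@@H](OCc2ccc3ccccc3c2)[C@@H](OCOCc2ccccc2)[C@H](OCc2ccc3ccccc3c2)[C@H](/C=C/B2OC(C)(C)C(C)(C)O2)O1
F0 | step 14 | none | none
A1 | alternative 1 | cyclohexa-1,5-dien-1-ylmethanol | OCC1=CCCC=C1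
A2 | alternative 1 | (1,2-epoxycyclohex-5-en-1-yl)methanol, oxirane oxygen on the face of the future C1 hydroxyl | OC[C@]1(O2)[C@@H]2CCC=C1
A3 | alternative 2 | 2,2-dimethyl-1,3-dioxan-5-one | CC1(C)OCC(=O)CO1
A4 | alternative 2 | acrolein | C=CC=O
A5 | alternative 2 | 6-hydroxy-3,3-dimethyl-2,4-dioxabicyclo[3.3.1]nonan-9-one (hydroxyl syn to the ketone bridge) | O=C1[C@H]2CC[C@@H](O)[C@@H]1OC(C)(C)O2
A6 | alternative 3 | D-glutamic acid | N[C@H](CCC(=O)O)C(=O)O
A7 | alternative 3 | (R)-2-(benzoyloxy)-5-oxohept-6-enal | C=CC(=O)CC[C@@H](OC(=O)c1ccccc1)C=O
A8 | alternative 3 | (3R,4R)-4-(benzoyloxy)-3-hydroxy-2-methylidenecyclohexan-1-one | C=C1C(=O)CC[C@@H](OC(=O)c2ccccc2)[C@@H]1O
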